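Compound numbers used below are those of the steps and the compound list. In 19 the ring is numbered O1, C2–C5, and Cα is the side-chain carbon bonded to C5.

## Analysis of the target

Target 19 is a single oxolane ring. C2 is quaternary (methyl and (E)-2-bromoethenyl), C3 carries bromine, C4 is an unsubstituted CH2, and C5 carries a side chain whose first carbon Cα is fully substituted (Br, CH3, CH2Cl). There are four stereocentres: 2S, 3R, 5R and αR. On the ring the C2 methyl, the C3 bromine and the C5 side chain share one face, and the bromoethenyl group stands alone on the other. Bromine is therefore trans to the alkenyl group and cis to the side chain. Cα is stereogenic only because CH3 and CH2Cl differ, and it has no hydrogen, so it cannot be corrected once set. The tertiary bromide is vicinal to a primary chloride and β to the ring oxygen (ionisation, E2, reductive elimination), C3 is a β-bromo ether, and the vinyl bromide rules out strongly reducing metals late in the route. The difficulty is that two tetrasubstituted carbons flank the ring oxygen, both bromine-bearing sp3 carbons are too hindered for SN2 introduction of bromide, and no hydroxyl or carbonyl group is left to steer anything. The plan rests on the sequence C5(H)–C4H2–C3–C2(CH3)–O1: a 1-methyl-1-silylallene delivers exactly this three-carbon unit to an aldehyde carbon that becomes C5, and the silicon it leaves on C3 marks where the ring bromine goes.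

## Retrosynthetic reasoning

**19 back to alkyne 17.** The C(sp2)–Br bond is cut first, through alkenylzirconium species 18. A syn hydrometalation of a terminal alkyne followed by bromination with retention fixes the E geometry, and the alkyne is an inert spectator until then. The forward step must add across the triple bond without touching three alkyl halides.

**17 and 16 back to ketal 15.** The C2–C(sp) bond is cut. C2 is bonded to O1, so it can be an oxocarbenium carbon that accepts a silylacetylene nucleophile. This builds the quaternary centre without any substitution at a hindered sp3 carbon. The forward reaction has to put the alkyne on the face opposite the C3 bromine.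

**15 back to bromo enol ether 14 and vinylsilane 13.** Both remaining bonds at C3 (C–H and C–Br) are traced to the C2=C3 enol ether. An electrophile adds to C3 on the face away from the C5 side chain, so the substituent that arrives last ends up trans to the side chain. Bromine must be cis to it, so bromine enters first by replacing silicon at the sp2 carbon (13 to 14), and the proton enters last (14 to 15). This is why the silicon of 13 is an asset rather than waste.

**13 back to aldehyde 7 and allene 12 (key disconnection).** C4–C5 and O1–C2 are cut together. Nowhere else does a single operation give the ring, the C2 methyl, the bare C4 methylene and a functional handle on C3 at once. The forward annulation must choose one face of an aldehyde whose α-carbon is quaternary.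

**12 back to 11, 10 and propargyl alcohol 8.** The allene comes from SN2′ delivery of a methyl group to a C-silylated propargylic sulfonate. The C–Si bond is made on the acetylide.

**7 back to diol 6 and epoxy alcohol 5.** The aldehyde carbon is revealed by cleaving a 1,2-diol, and the Cα–Br bond is cut as an invertive, hydroxyl-directed opening of a 2,3-epoxy alcohol at its tertiary carbon. This sets the quaternary bromide from a reagent-controlled epoxidation, not by asking an enzyme or a small-molecule catalyst to tell bromine from methyl on a prochiral precursor. The chloromethyl group is already present, which avoids a substitution at a neopentyl carbon beside the tertiary bromide.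

**5 back to allylic alcohol 4, then 3, 2 and prenyl acetate 1.** The epoxide is cut to the E-allylic alcohol. Its chlorine comes from an allylic alcohol, and that alcohol from oxidation of the E-methyl group of a prenyl ester. The E geometry matters twice: it fixes the configuration at the tertiary epoxide carbon, and it places CH2OH and CH2Cl on opposite faces of the epoxide so that the alkoxide cannot displace chloride.

## Alternatives that were turned down

**Alternative 1: Petasis–Ferrier rearrangement to an oxolan-3-one.**
- Disconnection: C4–C5, with the O1–C5 bond stored beforehand in the 4-methylene-1,3-dioxolane A1, an acetal of aldehyde 7 whose quaternary carbon already holds the methyl and a silylethynyl group.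
- Forward key step: Me2AlCl opens A1 at the acetal carbon, and the aluminium enolate attacks the O1=C5 oxocarbenium ion to give oxolan-3-one A2. Both acetal epimers of A1 give the same ion.
- For: it is convergent, and C2 arrives as a preformed quaternary centre with its two-carbon arm. No facial selection is needed at C2, and on that point it is stronger than the chosen route.
- Against:
  - The cation sits directly beside the tertiary C–Br and is made with an aluminium Lewis acid.
  - The chiral quaternary carbon of A1 needs its own asymmetric synthesis.
  - A carbonyl methylenation is needed in the presence of three halides.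
  - A2 has a ketone where the target has the C3 bromide. For a single invertive bromination the hydride would have to attack the carbonyl face that carries both the C2 methyl and the C5 side chain, whereas the open face lies next to the slim alkyne. The SN2 bromination that follows is at a carbon next to a quaternary centre.
- Comparison: the chosen route introduces the C3 bromine at an sp2 carbon with no substitution and needs no separate chiral C2 fragment. It pays with a facial selection at C2.

**Alternative 2: bromide-triggered opening of a bis-epoxide.**
- Disconnection: C3–Br and O1–C5, both as epoxide openings of bis-epoxy alcohol A3.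
- Forward key step: Ti(OiPr)4 and a dialkylammonium bromide open the 2,3-epoxy alcohol part at the carbon remote from the hydroxyl with inversion. The tertiary alkoxide left on C2 then attacks the second epoxide at its secondary carbon in a 5-exo closure to give A4.
- For: C2, C3 and C5 are each set by a stereospecific event from two reagent-controlled epoxidations, and bromine enters C3 by inversion. On ring stereocontrol this plan is stronger than the chosen one, which relies on facial selectivity at C5, C3 and C2.
- Against:
  - A4 has a tertiary alcohol on Cα where the target needs a tertiary bromide of defined configuration. Ionisation there would be assisted by the ring oxygen and by chlorine and would lead to scrambling, rearrangement or elimination, late in the synthesis.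
  - The second epoxide must open at its less substituted end.
  - The C2 hydroxymethyl group needs oxidation and a one-carbon homologation to become bromoethenyl.
- Comparison: the chosen route gives up stereospecificity in the ring. In exchange it sets Cα–Br at the outset by the same kind of invertive epoxide opening, on a four-carbon molecule where this is safe, and it is shorter after ring formation.

**Alternative 3: oxonium ylide formation and [2,3] shift.**
- Disconnection: O1–C2 and the bond from C2 to an allyl group, leading to the allyl ether diazoketone A5.
- Forward key step: Cu(acac)2 forms a copper carbenoid, the ether oxygen captures it to close the five-membered oxonium ylide, and the allyl group migrates from oxygen to C2 to give A6.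
- For: ring and quaternary C2 form in one step, and the usual preference places the migrating group trans to the C5 substituent, which is the relationship required. At C2 this is at least as dependable as the oxocarbenium alkynylation of the chosen route.
- Against:
  - Allyl has three carbons where the target has two, so isomerisation, oxidative cleavage and a new olefination are needed.
  - A6 is again a 3-ketone, with the same reduction and hindered SN2 problem as A2.
  - The ether of A5 must be made on an alcohol vicinal to the tertiary bromide, which closes to an epoxide under base.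
  - The carbenoid can be intercepted by bromine or chlorine lone pairs.
- Comparison: the step count after ring formation is clearly higher than in the chosen route.

Key step: step 10

Remark on the chemistry: ketal 15 is drawn without a descriptor at C2, because both anomers are expected and both give the same cation in step 13.

## Route

Step 1
Reactants: 1 3-methylbut-2-en-1-yl acetate (prenyl acetate)
Product: 2 (2E)-4-hydroxy-3-methylbut-2-en-1-yl acetate
Conditions: SeO2 (cat.), t-BuOOH, CH2Cl2, rt
Reagents that add atoms: tert-butyl hydroperoxide, CC(C)(C)OO
Why: Allylic oxidation with SeO2 (ene reaction, then [2,3]-sigmatropic shift) attacks the methyl group trans to the chain of a trisubstituted alkene, so the E-hydroxymethyl isomer should form; this is the lower homologue of the standard oxidation of geranyl esters.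

Step 2
Reactants: 2 (2E)-4-hydroxy-3-methylbut-2-en-1-yl acetate
Product: 3 (2E)-4-chloro-3-methylbut-2-en-1-yl acetate
Conditions: PPh3, CCl4, CH2Cl2, 0 °C→rt
Reagents that add atoms: carbon tetrachloride, ClC(Cl)(Cl)Cl
Why: Appel chlorination; chloride displaces the primary allylic oxyphosphonium group by SN2, which should leave the alkene geometry and the acetate untouched.

Step 3
Reactants: 3 (2E)-4-chloro-3-methylbut-2-en-1-yl acetate
Product: 4 (2E)-4-chloro-3-methylbut-2-en-1-ol
Conditions: K2CO3 (cat.), MeOH, 0 °C
Reagents that add atoms: none
Why: Base-catalysed transesterification of the acetate; with catalytic carbonate in the cold the allylic chloride should survive, as it does in the corresponding chlorinated terpenyl acetates.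

Step 4
Reactants: 4 (2E)-4-chloro-3-methylbut-2-en-1-ol
Product: 5 [(2R,3S)-3-(chloromethyl)-3-methyloxiran-2-yl]methanol
Conditions: Ti(OiPr)4 (cat.), D-(−)-diisopropyl tartrate (cat.), t-BuOOH, 4 Å MS, CH2Cl2, −20 °C
Reagents that add atoms: tert-butyl hydroperoxide, CC(C)(C)OO
Why: Sharpless asymmetric epoxidation of a 3,3-disubstituted E-allylic alcohol, a favourable substrate class; the D-(−)-tartrate catalyst gives the 2R epoxide, which for the E-alkene means 3S at the tertiary carbon. In this trans epoxide CH2OH and CH2Cl lie on opposite faces, so the alkoxide cannot displace chloride.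

Step 5
Reactants: 5 [(2R,3S)-3-(chloromethyl)-3-methyloxiran-2-yl]methanol
Product: 6 (2R,3R)-3-bromo-4-chloro-3-methylbutane-1,2-diol
Conditions: Ti(OiPr)4, Et2NH2Br, CH2Cl2, 0 °C→rt
Reagents that add atoms: diethylammonium bromide, CC[NH2+]CC.[Br-]
Why: Titanium-assisted opening of a 2,3-epoxy alcohol; the epoxide held on Ti(OiPr)4 through the C1 alkoxide is attacked by bromide at C3, the tertiary carbon remote from the hydroxyl, with inversion, which turns the 3S epoxide into the 3R tertiary bromide. C2 is not touched and is removed in the next step.

Step 6
Reactants: 6 (2R,3R)-3-bromo-4-chloro-3-methylbutane-1,2-diol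
Product: 7 (2R)-2-bromo-3-chloro-2-methylpropanal
Conditions: NaIO4/SiO2, CH2Cl2, rt; filtered, dried, used as solution
Reagents that add atoms: none
Why: Periodate cleavage of the 1,2-diol excises C1 and turns C2 into the aldehyde carbon; the α-carbon has no hydrogen and cannot epimerise, and the non-aqueous variant avoids the hydrate of this electrophilic aldehyde.

Step 7
Reactants: 8 prop-2-yn-1-ol (propargyl alcohol)
Product: 10 3-[tert-butyl(dimethyl)silyl]prop-2-yn-1-ol, via O,C-bis-silyl ether 9 (not isolated)
Conditions: n-BuLi (2.2 equiv), THF, −78 °C→0 °C; TBSCl (2.2 equiv), −78 °C→rt; then HCl (cat.), MeOH, rt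
Reagents that add atoms: tert-butyldimethylsilyl chloride, CC(C)(C)[Si](C)(C)Cl
Why: The dilithiated alkoxide–acetylide is silylated at carbon and at oxygen; acid-catalysed methanolysis then cleaves only the Si–O bond, because the alkynyl C–Si bond of this bulky silyl group is inert to dilute acid.

Step 8
Reactants: 10 3-[tert-butyl(dimethyl)silyl]prop-2-yn-1-ol
Product: 11 3-[tert-butyl(dimethyl)silyl]prop-2-yn-1-yl methanesulfonate
Conditions: MsCl, Et3N, CH2Cl2, −20 °C
Reagents that add atoms: methanesulfonyl chloride, CS(=O)(=O)Cl
Why: Sulfonylation of a primary propargylic alcohol; the mesylate is used without purification.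

Step 9
Reactants: 11 3-[tert-butyl(dimethyl)silyl]prop-2-yn-1-yl methanesulfonate
Product: 12 3-[tert-butyl(dimethyl)silyl]buta-1,2-diene
Conditions: MeMgCl, CuBr, LiBr, THF, −78 °C→rt
Reagents that add atoms: methylmagnesium chloride, C[Mg]Cl
Why: Copper-mediated SN2′ substitution of a propargylic sulfonate; the methylcopper species attacks the silyl-bearing alkyne carbon while the mesylate leaves from the other end, which gives the 1-methyl-1-silylallene and not the propargylic substitution product.

Step 10
Reactants: 7 (2R)-2-bromo-3-chloro-2-methylpropanal and 12 3-[tert-butyl(dimethyl)silyl]buta-1,2-diene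
Product: 13 tert-butyl{(5R)-5-[(2R)-2-bromo-1-chloropropan-2-yl]-2-methyl-4,5-dihydrofuran-3-yl}dimethylsilane
Conditions: TiCl4 (1.1 equiv), CH2Cl2, −78 °C; NaHCO3 (aq) quench
Reagents that add atoms: none
Why: TiCl4 binds the aldehyde oxygen of 7 and the unsubstituted CH2 terminus of allene 12 attacks the carbonyl carbon, so that C4–C5 forms and a vinyl cation appears on the central allene carbon, held by hyperconjugation with the neighbouring C–Si bond. A 1,2-shift of the silyl group then moves the positive charge to the methyl-bearing carbon, and the titanium alkoxide on C5 captures it, so that O1–C2 forms and TiCl4 is released. This ring closure is a 5-endo attack of oxygen on a linear vinyl cation, which has no stereoelectronic barrier because the empty orbital lies in the plane of the forming ring. The closest known reaction type is the TiCl4-promoted (3+2) annulation of 1-silylallenes with aldehydes to 3-silyl-4,5-dihydrofurans, in which a tert-butyl group on silicon suppresses loss of silicon to a homopropargylic alcohol. C5 is the only new stereocentre and is controlled by the quaternary α-carbon of 7: in the Cornforth arrangement the C–Br bond lies anti to C=O, the carbonyl faces are flanked by CH3 and by CH2Cl, and attack past the smaller CH3 gives 5R (the polar Felkin–Anh model, with C–Br anti to the incoming allene, leads to the same isomer). The step therefore needs facial selectivity between two groups of similar size and no chelation, and the substrate helps in that bromine and chlorine bind TiCl4 poorly and the α-carbon cannot epimerise. Regioselectivity is not in question because only the CH2 end of 12 leads to a silicon-stabilised cation. The reaction is run cold and briefly so that TiCl4 does not ionise the tertiary bromide, which is deactivated by the flanking carbonyl and chloromethyl groups.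

Step 11
Reactants: 13 tert-butyl{(5R)-5-[(2R)-2-bromo-1-chloropropan-2-yl]-2-methyl-4,5-dihydrofuran-3-yl}dimethylsilane
Product: 14 (5R)-3-bromo-5-[(2R)-2-bromo-1-chloropropan-2-yl]-2-methyl-4,5-dihydrofuran
Conditions: NBS (1.0 equiv), NaHCO3, MeCN, −30 °C→0 °C
Reagents that add atoms: N-bromosuccinimide, O=C1CCC(=O)N1Br
Why: ipso-Bromodesilylation of a vinylsilane; C3 is both the nucleophilic enol ether carbon and the silicon-bearing carbon, so bromine adds there, the oxocarbenium ion formed is β to silicon, and loss of the silyl group to succinimide restores the C2=C3 bond with bromine in place of silicon.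

Step 12
Reactants: 14 (5R)-3-bromo-5-[(2R)-2-bromo-1-chloropropan-2-yl]-2-methyl-4,5-dihydrofuran
Product: 15 (3R,5R)-3-bromo-5-[(2R)-2-bromo-1-chloropropan-2-yl]-2-methoxy-2-methyloxolane (both C2 anomers)
Conditions: CSA (cat.), MeOH, 0 °C→rt
Reagents that add atoms: methanol, CO
Why: Acid-catalysed addition of methanol to an enol ether (ketal formation), known also for β-bromo enol ethers. Protonation at C3 sets this centre: with the C5 side chain pseudo-equatorial, C5 is displaced toward the opposite face, and attack of the proton on that face is staggered with respect to the C4–H bonds and unhindered, so bromine should end up cis to the side chain (3R).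

Step 13
Reactants: 15 (3R,5R)-3-bromo-5-[(2R)-2-bromo-1-chloropropan-2-yl]-2-methoxy-2-methyloxolane
Product: 16 {[(2S,3R,5R)-3-bromo-5-[(2R)-2-bromo-1-chloropropan-2-yl]-2-methyloxolan-2-yl]ethynyl}trimethylsilane
Conditions: SnCl4, bis(trimethylsilyl)acetylene, CH2Cl2, −78 °C→−30 °C
Reagents that add atoms: bis(trimethylsilyl)acetylene, C[Si](C)(C)C#C[Si](C)(C)C
Why: Lewis-acid-mediated substitution of a ketal by an alkynylsilane; SnCl4 ionises the methoxy group of either anomer to the same cyclic oxocarbenium ion, and the silylacetylene attacks through a silicon-bearing carbon with loss of that silyl group. The alkyne should enter anti to the C3–Br bond (the 1,2-trans preference of α-bromo oxocarbenium ions), which is also the face remote from the C5 side chain, and this gives 2S.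

Step 14
Reactants: 16 {[(2S,3R,5R)-3-bromo-5-[(2R)-2-bromo-1-chloropropan-2-yl]-2-methyloxolan-2-yl]ethynyl}trimethylsilane
Product: 17 (2S,3R,5R)-3-bromo-5-[(2R)-2-bromo-1-chloropropan-2-yl]-2-ethynyl-2-methyloxolane
Conditions: K2CO3 (cat.), MeOH, 0 °C
Reagents that add atoms: none
Why: Base-catalysed methanolysis of the alkynyl C–Si bond; with catalytic carbonate in the cold the alkyl bromides and the chloride should not undergo E2 elimination or substitution.

Step 15
Reactants: 17 (2S,3R,5R)-3-bromo-5-[(2R)-2-bromo-1-chloropropan-2-yl]-2-ethynyl-2-methyloxolane
Product: 19 (2S,3R,5R)-3-bromo-5-[(2R)-2-bromo-1-chloropropan-2-yl]-2-[(E)-2-bromoethenyl]-2-methyloxolane, via alkenylzirconocene chloride 18 (not isolated)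
Conditions: Cp2Zr(H)Cl, THF, rt; then NBS, 0 °C
Reagents that add atoms: N-bromosuccinimide, O=C1CCC(=O)N1Br
Why: Hydrozirconation of a terminal alkyne is a syn addition that places zirconium on the terminal carbon, and bromination of the C–Zr bond with NBS occurs with retention, so the E vinyl bromide should result; Cp2Zr(H)Cl adds to alkynes much faster than it attacks alkyl bromides or chlorides.

## Compound list

1 | 3-methylbut-2-en-1-yl acetate (prenyl acetate) | CC(C)=CCOC(C)=O | starting material
2 | (2E)-4-hydroxy-3-methylbut-2-en-1-yl acetate | CC(=O)OC/C=C(\C)CO | intermediate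
3 | (2E)-4-chloro-3-methylbut-2-en-1-yl acetate | CC(=O)OC/C=C(\C)CCl | intermediate
4 | (2E)-4-chloro-3-methylbut-2-en-1-ol | OC/C=C(\C)CCl | intermediate
5 | [(2R,3S)-3-(chloromethyl)-3-methyloxiran-2-yl]methanol | OC[C@H]1O[C@]1(C)CCl | intermediate
6 | (2R,3R)-3-bromo-4-chloro-3-methylbutane-1,2-diol | OC[C@@H](O)[C@@](C)(Br)CCl | intermediate
7 | (2R)-2-bromo-3-chloro-2-methylpropanal | C[C@](Br)(CCl)C=O | intermediate
8 | prop-2-yn-1-ol (propargyl alcohol) | C#CCO | starting material
9 | tert-butyl({3-[tert-butyl(dimethyl)silyl]prop-2-yn-1-yl}oxy)dimethylsilane | CC(C)(C)[Si](C)(C)OCC#C[Si](C)(C)C(C)(C)C | intermediate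
10 | 3-[tert-butyl(dimethyl)silyl]prop-2-yn-1-ol | OCC#C[Si](C)(C)C(C)(C)C | intermediate
11 | 3-[tert-butyl(dimethyl)silyl]prop-2-yn-1-yl methanesulfonate | CS(=O)(=O)OCC#C[Si](C)(C)C(C)(C)C | intermediate
12 | 3-[tert-butyl(dimethyl)silyl]buta-1,2-diene | C=C=C(C)[Si](C)(C)C(C)(C)C | intermediate
13 | tert-butyl{(5R)-5-[(2R)-2-bromo-1-chloropropan-2-yl]-2-methyl-4,5-dihydrofuran-3-yl}dimethylsilane | C[C@](Br)(CCl)[C@H]1CC([Si](C)(C)C(C)(C)C)=C(C)O1 | intermediate
14 | (5R)-3-bromo-5-[(2R)-2-bromo-1-chloropropan-2-yl]-2-methyl-4,5-dihydrofuran | C[C@](Br)(CCl)[C@H]1CC(Br)=C(C)O1 | intermediate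
15 | (3R,5R)-3-bromo-5-[(2R)-2-bromo-1-chloropropan-2-yl]-2-methoxy-2-methyloxolane (both C2 anomers) | C[C@](Br)(CCl)[C@H]1C[C@@H](Br)C(C)(OC)O1 | intermediate
16 | {[(2S,3R,5R)-3-bromo-5-[(2R)-2-bromo-1-chloropropan-2-yl]-2-methyloxolan-2-yl]ethynyl}trimethylsilane | C[C@](Br)(CCl)[C@H]1C[C@@H](Br)[C@](C)(C#C[Si](C)(C)C)O1 | intermediate
17 | (2S,3R,5R)-3-bromo-5-[(2R)-2-bromo-1-chloropropan-2-yl]-2-ethynyl-2-methyloxolane | C[C@](Br)(CCl)[C@H]1C[C@@H](Br)[C@](C)(C#C)O1 | intermediate
18 | chlorobis(cyclopentadienyl){(E)-2-[(2S,3R,5R)-3-bromo-5-[(2R)-2-bromo-1-chloropropan-2-yl]-2-methyloxolan-2-yl]ethenyl}zirconium | C[C@](Br)(CCl)[C@H]1C[C@@H](Br)[C@](C)(/C=C/[Zr](Cl)(C2C=CC=C2)C2C=CC=C2)O1 | intermediate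
19 | (2S,3R,5R)-3-bromo-5-[(2R)-2-bromo-1-chloropropan-2-yl]-2-[(E)-2-bromoethenyl]-2-methyloxolane | C[C@](Br)(CCl)[C@H]1C[C@@H](Br)[C@](C)(/C=C/Br)O1 | target

## Step count and least certain steps

Total step count: 15. Longest linear sequence: 12 steps (steps 1–6, then 10–15); the allene branch (steps 7–9) joins at step 10.

**Step 10 (key step).**
- What may go wrong: the facial discrimination between CH3 and CH2Cl may be too weak and give a mixture at C5. The vinyl cation may lose silicon before the 1,2-shift and ring closure, or be captured by chloride. TiCl4 may ionise the tertiary bromide.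
- Fallback: C–C bond formation and ring closure are separated.
  - Setting out from 7, TiCl4-promoted propargylation with commercial 3-(trimethylsilyl)buta-1,2-diene (the trimethylsilyl analogue of 12, from which silicon is lost on purpose) would give (2R,3R)-2-bromo-1-chloro-2-methylhept-5-yn-3-ol F1.
  - If the carbinol centre forms unselectively, the mixture is oxidised with Dess–Martin periodinane to (2R)-2-bromo-1-chloro-2-methylhept-5-yn-3-one F2. This is reduced under reagent control (Corey–Bakshi–Shibata reduction, (S)-oxazaborolidine, catecholborane, −78 °C) back to F1.
  - Bromoetherification of F1 (NBS, MeCN, 0 °C; 5-endo attack of the hydroxyl on the bromine-activated alkyne) returns to the route at 14. Steps 10 and 11 are bypassed.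

**Step 13.**
- What may go wrong: the alkyne may enter on the wrong face of the oxocarbenium ion, because the conformer with bromine and side chain both pseudo-equatorial has a torsional preference for attack syn to bromine. The cation may also lose the C3 proton, which re-forms 14 and scrambles C3.
- Fallback: C2 is corrected under thermodynamic control through a cobalt-stabilised propargylic cation (Nicholas-type equilibration).
  - Setting out from 16 as its mixture of C2 epimers, Co2(CO)8 in CH2Cl2 gives the hexacarbonyldicobalt complex of 16 F3, also as a mixture.
  - BF3·OEt2 at −20 °C ionises the C2–O1 bond reversibly, and re-closure should place the bulky cobalt cluster trans to the C3 bromine.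
  - (NH4)2Ce(NO3)6 in acetone at 0 °C removes the metal and returns to the route at 16.

**Step 12.**
- What may go wrong: facial selectivity in the protonation of C3 may be poor, or C3 may erode through reversible ionisation and proton loss in the acidic alcohol.
- Fallback: the cation precursor is made irreversibly in an aprotic medium. Setting out from 14, anhydrous HCl in CH2Cl2 at −78 °C adds across the enol ether to give (3R,5R)-3-bromo-5-[(2R)-2-bromo-1-chloropropan-2-yl]-2-chloro-2-methyloxolane F4. This is not isolated; SnCl4 and bis(trimethylsilyl)acetylene are added to the same flask. The route is rejoined at 16 and ketal 15 is bypassed.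

**Step 5.**
- What may go wrong: bromide may attack C2 instead of C3, because the chloromethyl group makes the tertiary carbon less able to bear positive charge in the transition state.
- Fallback: the tertiary carbon is placed β to a carboxyl group, so that the electronic bias also directs attack there.
  - Setting out from 5, RuCl3/NaIO4 oxidation gives (2S,3S)-3-(chloromethyl)-3-methyloxirane-2-carboxylic acid F5.
  - HBr in Et2O at 0 °C opens F5 at C3 with inversion to (2R,3R)-3-bromo-4-chloro-2-hydroxy-3-methylbutanoic acid F6.
  - Oxidative decarboxylation of this α-hydroxy acid with Pb(OAc)4 returns to the route at 7.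

**Step 15.**
- What may go wrong: the zirconium hydride may reduce or eliminate the C–Br bonds, or addition may be slow next to the quaternary C2.
- Fallback: a different metal and mechanism are used. Setting out from 17, PdCl2(PPh3)2-catalysed syn hydrostannylation with Bu3SnH (no radical initiator) gives tributyl{(E)-2-[(2S,3R,5R)-3-bromo-5-[(2R)-2-bromo-1-chloropropan-2-yl]-2-methyloxolan-2-yl]ethenyl}stannane F7. Bromodestannylation with NBS at 0 °C, with retention, returns to the route at 19.

## Further compounds

F1 | step 10 | (2R,3R)-2-bromo-1-chloro-2-methylhept-5-yn-3-ol | C[C@](Br)(CCl)[C@H](O)CC#CC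
F2 | step 10 | (2R)-2-bromo-1-chloro-2-methylhept-5-yn-3-one | C[C@](Br)(CCl)C(=O)CC#CC
F3 | step 13 | hexacarbonyldicobalt complex of 16, Co2(CO)6 bound to the C≡C bond | C[C@](Br)(CCl)[C@H]1C[C@@H](Br)[C@](C)(C23C4([Si](C)(C)C)[Co]2(=C=O)(=C=O)(=C=O)[Co]34(=C=O)(=C=O)=C=O)O1
F4 | step 12 | (3R,5R)-3-bromo-5-[(2R)-2-bromo-1-chloropropan-2-yl]-2-chloro-2-methyloxolane | C[C@](Br)(CCl)[C@H]1C[C@@H](Br)C(C)(Cl)O1
F5 | step 5 | (2S,3S)-3-(chloromethyl)-3-methyloxirane-2-carboxylic acid | OC(=O)[C@H]1O[C@]1(C)CCl
F6 | step 5 | (2R,3R)-3-bromo-4-chloro-2-hydroxy-3-methylbutanoic acid | OC(=O)[C@@H](O)[C@@](C)(Br)CCl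
F7 | step 15 | tributyl{(E)-2-[(2S,3R,5R)-3-bromo-5-[(2R)-2-bromo-1-chloropropan-2-yl]-2-methyloxolan-2-yl]ethenyl}stannane | C[C@](Br)(CCl)[C@H]1C[C@@H](Br)[C@](C)(/C=C/[Sn](CCCC)(CCCC)CCCC)O1
A1 | alternative 1 | (5S)-2-[(2R)-2-bromo-1-chloropropan-2-yl]-5-methyl-4-methylidene-5-[(trimethylsilyl)ethynyl]-1,3-dioxolane (both acetal epimers) | C[C@](Br)(CCl)C1OC(=C)[C@](C)(C#C[Si](C)(C)C)O1
A2 | alternative 1 | (2S,5R)-5-[(2R)-2-bromo-1-chloropropan-2-yl]-2-methyl-2-[(trimethylsilyl)ethynyl]oxolan-3-one | C[C@](Br)(CCl)[C@H]1CC(=O)[C@](C)(C#C[Si](C)(C)C)O1
A3 | alternative 2 | [(2S,3S)-3-{[(2S,3R)-3-(chloromethyl)-3-methyloxiran-2-yl]methyl}-2-methyloxiran-2-yl]methanol | OC[C@]1(C)O[C@H]1C[C@@H]1O[C@@]1(C)CCl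
A4 | alternative 2 | (2R)-2-[(2R,4R,5S)-4-bromo-5-(hydroxymethyl)-5-methyloxolan-2-yl]-1-chloropropan-2-ol | C[C@](O)(CCl)[C@H]1C[C@@H](Br)[C@](C)(CO)O1
A5 | alternative 3 | (5R,6R)-6-bromo-7-chloro-2-diazo-6-methyl-5-(prop-2-en-1-yloxy)heptan-3-one | C[C@](Br)(CCl)[C@H](OCC=C)CC(=O)C(C)=[N+]=[N-]
A6 | alternative 3 | (2S,5R)-5-[(2R)-2-bromo-1-chloropropan-2-yl]-2-methyl-2-(prop-2-en-1-yl)oxolan-3-one | C[C@](Br)(CCl)[C@H]1CC(=O)[C@](C)(CC=C)O1
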